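**Plan**

1. Retrosynthesis (gibberellane numbering): after the C7 ester, the C13–C16 bond of ring D is cut as a retro 1,2-vinyl shift, giving a methylenecyclobutyl ketone (four-membered ring C8–C14–C16–C15, C13=O). C8–C15/C14–C16 then fall to an enone–allene [2+2], the 2,3-diol to an alkene, C4–C5 to a lactone-tethered intramolecular Michael addition, C2=C3 to ring-closing metathesis, C8=C14/C9–C11 to a Michael/aldol annulation and C10–C1 to an allyl addition.
2. Enabling feature: in ring D (C8, C14, C13, C16, C15) the bridgehead carbinol C13 is bonded directly to the vinyl carbon C16 of the exocyclic C16=C17 alkene. With C16 held on C14 in a four-membered ring, a ketyl at C13 is homoallylic to C16=C17, so one 1,2-vinyl shift makes the tertiary alcohol, keeps the methylene and expands the four-membered ring to ring D.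
3. Forward order: ring B (chiral-pool cyclopentenone) → ring C → seven-membered lactone → ring A plus γ-lactone → 2,3-diol → cyclobutane → ring D → free acid.
4. Stereochemistry: C10 from the (S)-silyloxy centre of 1 (relayed, then oxidised away); C9 anti to the allyl group (also the stable epimer); C4/C5 forced by the lactone tether; C6 by equilibration; C2/C3 by dihydroxylation anti to the lactone bridge; C8 by photocycloaddition syn to H9; C13 forced by the bicycle.

Key step: step 17

Remark: the target gibberellin is 2β,3β,13-trihydroxy-20-norgibberell-16-ene-7,19-dioic acid 19,10-lactone. Gibberellane numbering is used for the atoms of all intermediates. Centres that are later destroyed or equilibrated (the silyl-bearing carbon in 7, C13 in 13–19, C4 in 16–17, C6 in 18–19) are carried as epimer mixtures and left undefined in the SMILES.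

**Route**

Step 1
Reactants: 1 (S)-4-(tert-butyldimethylsilyloxy)cyclopent-2-en-1-one; 2 allylmagnesium bromide
Product: 3 (1R,4S)-1-allyl-4-(tert-butyldimethylsilyloxy)cyclopent-2-en-1-ol
Conditions: CH2=CHCH2MgBr, THF, –78 °C; aq. NH4Cl
Reagents that add atoms: allylmagnesium bromide (2), C=CC[Mg]Br
Why: 1,2-addition of the allyl Grignard reagent to the enone carbonyl should occur anti to the silyloxy group, setting the tertiary carbinol (future C10) with allyl trans to OTBS.

Step 2
Reactants: 3 (1R,4S)-1-allyl-4-(tert-butyldimethylsilyloxy)cyclopent-2-en-1-ol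
Product: 4 (1R,4S)-1-allylcyclopent-2-ene-1,4-diol
Conditions: Bu4NF, THF, 0 °C
Reagents that add atoms: none
Why: fluoride-mediated silyl ether cleavage frees the secondary allylic alcohol and leaves the tertiary carbinol untouched.

Step 3
Reactants: 4 (1R,4S)-1-allylcyclopent-2-ene-1,4-diol
Product: 5 (R)-4-allyl-4-hydroxycyclopent-2-en-1-one
Conditions: MnO2, CH2Cl2, rt
Reagents that add atoms: none
Why: MnO2 oxidises only the secondary allylic alcohol, so the original stereocentre is erased after relaying its chirality to the quaternary carbinol.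

Step 4
Reactants: 5 (R)-4-allyl-4-hydroxycyclopent-2-en-1-one; 6 3-(trimethylsilyl)but-3-en-2-one
Product: 8 (4S,5S)-4-allyl-4-hydroxy-5-(3-oxobutyl)cyclopent-2-en-1-one, via α-silyl diketone 7 (not isolated)
Conditions: LiN(iPr)2 (2.2 equiv), THF, –78 °C; 6, –78 °C; AcOH; then KF, MeOH, rt
Reagents that add atoms: 3-(trimethylsilyl)but-3-en-2-one (6), CC(=O)C(=C)[Si](C)(C)C
Why: kinetic α′-deprotonation of the alkoxide enone gives a dianion (an alkoxide cannot β-eliminate) whose Michael addition to the α-silyl vinyl ketone should occur anti to the allyl group, placing the side chain (future C11–C14) cis to the oxygen, and fluoride then cleaves the C–Si bond.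

Step 5
Reactants: 8 (4S,5S)-4-allyl-4-hydroxy-5-(3-oxobutyl)cyclopent-2-en-1-one
Product: 9 4-allyl-4-hydroxy-2-iodo-5-(3-oxobutyl)cyclopent-2-en-1-one (configuration as in 8)
Conditions: I2, pyridine, CH2Cl2, rt
Reagents that add atoms: iodine, II
Why: α-iodination of the enone by the pyridine addition/iodination/elimination sequence takes place only at the α-carbon of the conjugated ketone (future C6).

Step 6
Reactants: 9 4-allyl-4-hydroxy-2-iodo-5-(3-oxobutyl)cyclopent-2-en-1-one; 10 carbon monoxide
Product: 11 methyl 3-allyl-3-hydroxy-5-oxo-4-(3-oxobutyl)cyclopent-1-ene-1-carboxylate (3-OH and side chain cis)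
Conditions: CO (1 atm), MeOH, Pd(OAc)2 (5 mol%), PPh3, Et3N, DMF, 50 °C
Reagents that add atoms: carbon monoxide (10), [C-]#[O+]; methanol, CO
Why: palladium-catalysed methoxycarbonylation of the vinyl iodide (oxidative addition to zerovalent palladium, CO insertion, methanolysis) installs the C7 ester without touching the isolated alkene or the ketones.

Step 7
Reactants: 11 methyl 3-allyl-3-hydroxy-5-oxo-4-(3-oxobutyl)cyclopent-1-ene-1-carboxylate
Product: 12 methyl 1-allyl-1-hydroxy-5-oxo-5,6,7,7a-tetrahydro-1H-indene-3-carboxylate (1-OH cis to C7, allyl cis to H-7a)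
Conditions: pyrrolidine (0.3 equiv), AcOH (0.3 equiv), CH2Cl2, rt
Reagents that add atoms: none
Why: amine/acid-mediated intramolecular aldol condensation of the methyl ketone onto the ring ketone (second half of a Robinson annulation) closes ring C as the C8=C14 dienone, and the enolisable C9 centre should settle trans to the allyl group.

Step 8
Reactants: 12 methyl 1-allyl-1-hydroxy-5-oxo-5,6,7,7a-tetrahydro-1H-indene-3-carboxylate
Product: 13 methyl 1-allyl-1,5-dihydroxy-5,6,7,7a-tetrahydro-1H-indene-3-carboxylate (C13 epimers)
Conditions: NaBH4, CeCl3·7H2O, MeOH, –78 °C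
Reagents that add atoms: none
Why: Luche reduction delivers hydride 1,2 to the dienone carbonyl, removing the group that would acidify H9 in the coming base steps; the C13 configuration is immaterial because the centre is re-oxidised in step 14.

Step 9
Reactants: 13 methyl 1-allyl-1,5-dihydroxy-5,6,7,7a-tetrahydro-1H-indene-3-carboxylate
Product: 14 methyl 1-allyl-5-(tert-butyldimethylsilyloxy)-1-hydroxy-5,6,7,7a-tetrahydro-1H-indene-3-carboxylate
Conditions: TBSCl, imidazole, DMF, 0 °C
Reagents that add atoms: tert-butyldimethylsilyl chloride, CC(C)(C)[Si](C)(C)Cl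
Why: the secondary allylic alcohol is silylated selectively because the tertiary carbinol is too hindered for TBSCl/imidazole.

Step 10
Reactants: 14 methyl 1-allyl-5-(tert-butyldimethylsilyloxy)-1-hydroxy-5,6,7,7a-tetrahydro-1H-indene-3-carboxylate; 15 2-methylbut-3-enoic acid (racemic)
Product: 16 2-methylbut-3-enoate ester of 14 at the tertiary (C10) hydroxyl (C4 epimers)
Conditions: 15, DCC, DMAP (1 equiv), CH2Cl2, 0 °C → rt
Reagents that add atoms: 2-methylbut-3-enoic acid (15), C=CC(C)C(=O)O
Why: Steglich esterification acylates the remaining tertiary alcohol with the β,γ-unsaturated acid under conditions mild enough to keep the vinyl group out of conjugation; both C4 epimers serve because C4 is enolised in step 12.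

Step 11
Reactants: 16 2-methylbut-3-enoate ester of 14
Product: 17 spiro lactone: 3-methyl-3,6-dihydrooxepin-2(7H)-one ring (O–C19(=O)–C4H(CH3)–C3H=C2H–C1H2) spiro-fused through C10 to the bicyclic diene ester
Conditions: second-generation Grubbs catalyst (5 mol%), CH2Cl2 (3 mM), 40 °C
Reagents that add atoms: none
Why: ring-closing metathesis joins the allyl and vinyl termini (the conjugated trisubstituted diene ester is inert) to give the seven-membered lactone containing the C2=C3 alkene.

Step 12
Reactants: 17 spiro seven-membered lactone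
Product: 18 methyl 13-(tert-butyldimethylsilyloxy)-15,16,17,20-tetranorgibberella-2,8(14)-dien-7-oate 19,10-lactone (natural configuration at C4, C5, C9, C10; C6 and C13 epimers)
Conditions: KN(SiMe3)2, THF, –78 → –30 °C; AcOH, –78 °C
Reagents that add atoms: none
Why: deprotonation at C4 (α to the lactone carbonyl and allylic) gives a dienolate whose α-carbon adds to C5 of the unsaturated ester in an intramolecular Michael addition held by the lactone tether, closing ring A and the γ-lactone at once; C4 and C5 can only form with the lactone bridge cis on ring B and so are dictated by C10, and kinetic α-protonation of the ester dienolate keeps the C8=C14 alkene.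

Step 13
Reactants: 18 silyl ether lactone
Product: 19 methyl 13-hydroxy-15,16,17,20-tetranorgibberella-2,8(14)-dien-7-oate 19,10-lactone (C6 and C13 epimers)
Conditions: HF·pyridine, THF, 0 °C → rt
Reagents that add atoms: none
Why: HF·pyridine removes the silyl ether under non-basic conditions, so the ester is not enolised.

Step 14
Reactants: 19 allylic alcohol lactone
Product: 20 methyl 13-oxo-15,16,17,20-tetranorgibberella-2,8(14)-dien-7-oate 19,10-lactone (6β-ester, natural configuration at C4, C5, C6, C9, C10)
Conditions: Dess–Martin periodinane, CH2Cl2, rt; after work-up Et3N (0.2 equiv), CH2Cl2, rt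
Reagents that add atoms: none
Why: Dess–Martin oxidation gives the conjugated enone directly, and catalytic Et3N should equilibrate the doubly activated C6 centre (γ to the enone, α to the ester) to the epimer with the ester trans to C4, while H9 is not acidic enough to be removed.

Step 15
Reactants: 20 enone lactone
Product: 21 methyl 2β,3β-dihydroxy-13-oxo-15,16,17,20-tetranorgibberell-8(14)-en-7-oate 19,10-lactone
Conditions: OsO4 (2 mol%), N-methylmorpholine N-oxide, acetone/H2O, 0 °C → rt
Reagents that add atoms: N-methylmorpholine N-oxide, C[N+]1([O-])CCOCC1; water, O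
Why: catalytic dihydroxylation attacks only the isolated cis alkene (the enone is electron-poor) and should do so from the face of ring A opposite to the lactone bridge, giving the 2β,3β-diol.

Step 16
Reactants: 21 diol enone; 22 allene
Product: 23 photoadduct: cis-fused methylenecyclobutane on C8–C14 (C15H2 on C8 syn to H9, C16(=C17H2) on C14), 13-ketone, 2β,3β-diol, 19,10-lactone, C7 methyl ester
Conditions: allene (excess), hν (350 nm, Pyrex), THF, –78 °C
Reagents that add atoms: allene (22), C=C=C
Why: enone–allene [2+2] photocycloaddition gives the head-to-head adduct (central allene carbon on the α-carbon C14), and the C8–C15 bond should form syn to H9 (cis-fused hydrindane, the usual outcome for hydrindenones) on the face of ring B not covered by the lactone bridge, which sets C8; C14 is cis-fused and ceases to be a stereocentre in step 17.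

Step 17
Reactants: 23 photoadduct
Product: 24 methyl 2β,3β,13-trihydroxy-20-norgibberell-16-en-7-oate 19,10-lactone (7-methyl ester of the target)
Conditions: SmI2 (2.5 equiv), HMPA, t-BuOH, THF, –78 → 0 °C
Reagents that add atoms: none
Why: Proposed new method: single-electron transfer from SmI2 to the C13 ketone gives a ketyl that is homoallylic to the exocyclic C16=C17 bond; 3-exo attack of C13 on C16 and opening of the resulting cyclopropylcarbinyl radical by cleavage of the strained cyclobutane bond C14–C16 amounts to a 1,2-vinyl shift from C14 to C13, and the C14 radical is then reduced and protonated by t-BuOH. The closest known reaction types are the homoallyl–homoallyl radical rearrangement that converts bicyclo[2.2.2]octenyl into bicyclo[3.2.1]octenyl radicals, SmI2 ketyl–olefin additions and the SmI2-induced opening of cyclobutanes next to a ketyl. Ring D (C8, C14, C13, C16, C15) is formed from the four-membered ring (C8, C14, C16, C15) by one-carbon ring expansion, C13 being inserted between C14 and C16 through a 3-exo-trig closure followed by ring opening. The only new stereocentre, the bridgehead C13, can form in one way only because C16 stays tied through C15 to the face of C8 fixed in step 16. The step needs the ketyl to engage the exocyclic cyclobutane bond C14–C16 and not the ring-fusion bond C14–C8; this should be secured by the better overlap of the exocyclic bond with the ketyl orbital and by the vinyl group, which offers the low-barrier 3-exo path, while about 26 kcal/mol of ring strain is released. Loss of the C13 oxygen from the C14 organosamarium is excluded because it would give a bridgehead alkene.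

Step 18
Reactants: 24 methyl 2β,3β,13-trihydroxy-20-norgibberell-16-en-7-oate 19,10-lactone
Product: 25 2β,3β,13-trihydroxy-20-norgibberell-16-ene-7,19-dioic acid 19,10-lactone (the target gibberellin)
Conditions: n-PrSLi, HMPA, rt; then aq. HCl to pH 3
Reagents that add atoms: none
Why: SN2 demethylation by the thiolate (attack at the ester methyl carbon) frees the C7 acid without opening the lactone and without exposing the 3-hydroxy lactone (a β-hydroxy carbonyl unit) to hydroxide, so retro-aldol epimerisation at C3 is avoided.

**Compound list**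

1 | (S)-4-(tert-butyldimethylsilyloxy)cyclopent-2-en-1-one | CC(C)(C)[Si](C)(C)O[C@@H]1C=CC(=O)C1 | starting material
2 | allylmagnesium bromide | C=CC[Mg]Br | starting material
3 | (1R,4S)-1-allyl-4-(tert-butyldimethylsilyloxy)cyclopent-2-en-1-ol (allyl trans to OTBS) | CC(C)(C)[Si](C)(C)O[C@@H]1C=C[C@@](O)(CC=C)C1 | intermediate
4 | (1R,4S)-1-allylcyclopent-2-ene-1,4-diol (cis diol) | O[C@@H]1C=C[C@@](O)(CC=C)C1 | intermediate
5 | (R)-4-allyl-4-hydroxycyclopent-2-en-1-one | O=C1C=C[C@@](O)(CC=C)C1 | intermediate
6 | 3-(trimethylsilyl)but-3-en-2-one | CC(=O)C(=C)[Si](C)(C)C | starting material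
7 | 4-allyl-4-hydroxy-5-[3-oxo-2-(trimethylsilyl)butyl]cyclopent-2-en-1-one (side chain cis to OH; not isolated) | CC(=O)C(C[C@@H]1C(=O)C=C[C@@]1(O)CC=C)[Si](C)(C)C | intermediate
8 | (4S,5S)-4-allyl-4-hydroxy-5-(3-oxobutyl)cyclopent-2-en-1-one (side chain cis to OH) | CC(=O)CC[C@@H]1C(=O)C=C[C@@]1(O)CC=C | intermediate
9 | 4-allyl-4-hydroxy-2-iodo-5-(3-oxobutyl)cyclopent-2-en-1-one (configuration as in 8) | CC(=O)CC[C@@H]1C(=O)C(I)=C[C@@]1(O)CC=C | intermediate
10 | carbon monoxide | [C-]#[O+] | starting material
11 | methyl 3-allyl-3-hydroxy-5-oxo-4-(3-oxobutyl)cyclopent-1-ene-1-carboxylate (3-OH and side chain cis) | CC(=O)CC[C@@H]1C(=O)C(C(=O)OC)=C[C@@]1(O)CC=C | intermediate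
12 | methyl 1-allyl-1-hydroxy-5-oxo-5,6,7,7a-tetrahydro-1H-indene-3-carboxylate (1-OH cis to C7) | O=C1C=C2[C@@H](CC1)[C@@](CC=C)(O)C=C2C(=O)OC | intermediate
13 | methyl 1-allyl-1,5-dihydroxy-5,6,7,7a-tetrahydro-1H-indene-3-carboxylate (C13 epimers) | OC1C=C2[C@@H](CC1)[C@@](CC=C)(O)C=C2C(=O)OC | intermediate
14 | methyl 1-allyl-5-(tert-butyldimethylsilyloxy)-1-hydroxy-5,6,7,7a-tetrahydro-1H-indene-3-carboxylate | CC(C)(C)[Si](C)(C)OC1C=C2[C@@H](CC1)[C@@](CC=C)(O)C=C2C(=O)OC | intermediate
15 | 2-methylbut-3-enoic acid (racemic) | C=CC(C)C(=O)O | starting material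
16 | 2-methylbut-3-enoate ester of 14 at the tertiary C10 hydroxyl (C4 epimers) | CC(C)(C)[Si](C)(C)OC1C=C2[C@@H](CC1)[C@@](CC=C)(OC(=O)C(C)C=C)C=C2C(=O)OC | intermediate
17 | spiro seven-membered lactone (3-methyl-3,6-dihydrooxepin-2(7H)-one spiro-fused at C10 to the bicyclic diene ester) | CC(C)(C)[Si](C)(C)OC1C=C2[C@@H](CC1)[C@]3(CC=CC(C)C(=O)O3)C=C2C(=O)OC | intermediate
18 | methyl 13-(tert-butyldimethylsilyloxy)-15,16,17,20-tetranorgibberella-2,8(14)-dien-7-oate 19,10-lactone (C6 and C13 epimers) | CC(C)(C)[Si](C)(C)OC1C=C2[C@@H](CC1)[C@@]34CC=C[C@@](C)(C(=O)O3)[C@H]4C2C(=O)OC | intermediate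
19 | methyl 13-hydroxy-15,16,17,20-tetranorgibberella-2,8(14)-dien-7-oate 19,10-lactone (C6 and C13 epimers) | OC1C=C2[C@@H](CC1)[C@@]34CC=C[C@@](C)(C(=O)O3)[C@H]4C2C(=O)OC | intermediate
20 | methyl 13-oxo-15,16,17,20-tetranorgibberella-2,8(14)-dien-7-oate 19,10-lactone (6β-ester) | O=C1C=C2[C@@H](CC1)[C@@]34CC=C[C@@](C)(C(=O)O3)[C@H]4[C@@H]2C(=O)OC | intermediate
21 | methyl 2β,3β-dihydroxy-13-oxo-15,16,17,20-tetranorgibberell-8(14)-en-7-oate 19,10-lactone | O=C1C=C2[C@@H](CC1)[C@@]34C[C@H](O)[C@H](O)[C@@](C)(C(=O)O3)[C@H]4[C@@H]2C(=O)OC | intermediate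
22 | allene (propadiene) | C=C=C | starting material
23 | allene photoadduct of 21 (cis-fused methylenecyclobutane: C15 on C8 syn to H9, C16 on C14; 13-ketone) | C=C1C[C@]23[C@H]1C(=O)CC[C@H]2[C@@]45C[C@H](O)[C@H](O)[C@@](C)(C(=O)O4)[C@H]5[C@@H]3C(=O)OC | intermediate
24 | methyl 2β,3β,13-trihydroxy-20-norgibberell-16-en-7-oate 19,10-lactone (7-methyl ester of the target) | C=C1C[C@]23C[C@@]1(O)CC[C@H]2[C@@]12C[C@H](O)[C@H](O)[C@@](C)(C(=O)O1)[C@H]2[C@@H]3C(=O)OC | intermediate
25 | 2β,3β,13-trihydroxy-20-norgibberell-16-ene-7,19-dioic acid 19,10-lactone (the target gibberellin) | C=C1C[C@]23C[C@@]1(O)CC[C@H]2[C@@]12C[C@H](O)[C@H](O)[C@@](C)(C(=O)O1)[C@H]2[C@@H]3C(=O)O | target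

**Step count and risks**

Total steps: 18. Longest linear sequence: 18 steps (1 → 25).

Steps most likely to fail:

1. Step 17 (Proposed new method). The ketyl may be reduced and protonated to the secondary alcohol before the vinyl shift, or the cyclobutane may open by cleavage of the ring-fusion bond or by hydrogen abstraction after ring opening. Fallback, known chemistry, from 21 back to 24: the diol is protected with 2,2-dimethoxypropane and pyridinium p-toluenesulfonate to give the enone acetonide F1. Conjugate propargylation with allenyltributylstannane and TiCl4 (CH2Cl2, –78 °C; axial attack syn to H9) gives the β-propargyl ketone F2 with quaternary C8. SmI2/HMPA/t-BuOH then effects the ketyl–alkyne 5-exo-dig reductive cyclisation, forming C13–C16 with the bridgehead hydroxyl and the exocyclic methylene, to give the 2,3-acetonide methyl ester F3 (the 2,3-O-isopropylidene derivative of 24). Aqueous acetic acid removes the acetonide and returns 24. This detour closes ring D directly, does not pass through 23, and so also serves if the facial or regiochemical selectivity of step 16 is poor.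

2. Step 12. Carbon–carbon bond formation may be slow because the enolate double bond lies inside the forming five-membered lactone ring, so that orbital overlap at C4 is limited. Proton transfer, migration of the C2=C3 alkene into conjugation, a [3,3] shift of the allylic ester enolate or decomposition of the dienolate could then compete. Fallback, from 14 back to 18: acylation with 2-bromopropionyl bromide and pyridine gives the α-bromopropionate F4. Bu3SnH/AIBN in refluxing benzene (slow addition) closes the γ-lactone by 5-exo-trig radical cyclisation onto C5 to give the bicyclic lactone F5 (C4–H, C4–CH3). Double deprotonation with LiN(iPr)2 and aldol reaction of the more basic lactone enolate with acetaldehyde on the convex face gives the aldol adduct F6. Dehydration with Martin sulfurane gives the C4-vinyl lactone F7, and ring-closing metathesis with second-generation Grubbs catalyst closes ring A to 18.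

3. Step 7. The amine or a second molecule may add to the doubly activated C5=C6 alkene, and the tertiary C10 carbinol may lose water with aromatisation of ring C. Fallback, from 9 back to 12: ring C is closed before the ester is present, by the same pyrrolidine/AcOH aldol condensation on the far less electrophilic iodoenone, to give the bicyclic iodo dienone F8. Palladium-catalysed methoxycarbonylation (Pd(OAc)2, PPh3, CO, MeOH, Et3N) of its vinyl iodide then gives 12.

**Further compounds**

F1 | step 17 | 2,3-O-isopropylidene derivative of enone 21 | O=C1C=C2[C@@H](CC1)[C@@]34C[C@@H]5OC(C)(C)O[C@@H]5[C@@](C)(C(=O)O3)[C@H]4[C@@H]2C(=O)OC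
F2 | step 17 | 8-propargyl 13-ketone acetonide (β-propargyl ketone, C8 quaternary) | C#CC[C@]12CC(=O)CC[C@H]1[C@@]34C[C@@H]5OC(C)(C)O[C@@H]5[C@@](C)(C(=O)O3)[C@H]4[C@@H]2C(=O)OC
F3 | step 17 | 2,3-acetonide methyl ester (2,3-O-isopropylidene derivative of 24) | C=C1C[C@]23C[C@@]1(O)CC[C@H]2[C@@]45C[C@@H]6OC(C)(C)O[C@@H]6[C@@](C)(C(=O)O4)[C@H]5[C@@H]3C(=O)OC
F4 | step 12 | 2-bromopropionate ester of 14 at the C10 hydroxyl | CC(C)(C)[Si](C)(C)OC1C=C2[C@@H](CC1)[C@@](CC=C)(OC(=O)C(C)Br)C=C2C(=O)OC
F5 | step 12 | 10-allyl 19,10-lactone with C4–H and C4–CH3 (C4, C6 and C13 epimers) | CC(C)(C)[Si](C)(C)OC1C=C2[C@@H](CC1)[C@@]3(CC=C)OC(=O)C(C)[C@H]3C2C(=O)OC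
F6 | step 12 | C4-(1-hydroxyethyl) lactone (aldol adduct, new group cis to the C10 allyl) | CC(C)(C)[Si](C)(C)OC1C=C2[C@@H](CC1)[C@@]3(CC=C)OC(=O)[C@](C)(C(C)O)[C@H]3C2C(=O)OC
F7 | step 12 | C4-vinyl C10-allyl lactone | CC(C)(C)[Si](C)(C)OC1C=C2[C@@H](CC1)[C@@]3(CC=C)OC(=O)[C@](C)(C=C)[C@H]3C2C(=O)OC
F8 | step 7 | 1-allyl-1-hydroxy-3-iodo-1,6,7,7a-tetrahydro-5H-inden-5-one (configuration as in 12) | O=C1C=C2[C@@H](CC1)[C@@](CC=C)(O)C=C2I
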